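**Remark on the chemistry:** the target is achiral, so no stereocontrol is needed. Ring A is the tribrominated phenol ring (C1 OH, C2 ether oxygen, Br on C3, C4, C6) and ring B is the 2-bromophenyl ring. Diazo oxides such as 5 can decompose violently when dry, so 5 would be handled only in solution, cold and in the dark.

A direct plan would couple 2-bromo-6-methoxyphenol A1 with 1-bromo-2-iodobenzene A2 in a copper-mediated Ullmann ether synthesis to give 1-bromo-2-(2-bromophenoxy)-3-methoxybenzene A3. It would then cleave the methyl ether with BBr3 to 3-bromo-2-(2-bromophenoxy)phenol A4 and finish by twofold bromination. Its weakest steps would be: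
- the O-arylation, in which a phenol flanked by OMe and Br would have to attack an ortho-substituted aryl halide while copper tells the one C–I bond from the C–Br bonds of both partners and of the product;
- the ether cleavage, which would add a step without adding complexity;
- the final bromination, which would have to stop at C4 and C6 of the phenol ring and spare the position para to oxygen in the aryloxy ring.

**Strategy.** The route rests on cutting the bond between C2 of ring A and the ether oxygen. Ring B would arrive as intact 2-bromophenol and ring A as an ortho-quinone diazide, a masked 2-oxidoaryl carbene. This exploits the C1–OH/C2–OAr catechol monoether pattern of ring A: loss of N2 from C2 and insertion into the O–H bond of the phenol would form the hindered diaryl ether bond and release the C1 hydroxyl in the same operation, with all four bromines already in place. No copper or palladium would meet a C–Br bond, no phenol protecting group would be carried, and no bromination would follow the union of the rings.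

Key step: step 4

Step 1
Reactants: 1 3-bromo-2-nitrophenol
Product: 3 3,4,6-tribromo-2-nitrophenol, via 3,4-dibromo-2-nitrophenol 2 (not isolated)
Conditions: Br2 (2.1 equiv), AcOH, rt to 50 °C
Reagents that add atoms: bromine, BrBr
Why: Electrophilic aromatic bromination in which the hydroxyl group (ortho/para), the nitro group (meta) and the C3 bromine (ortho/para) all direct to C4 and C6, so the deactivated C5 should stay free and the bromine pattern of ring A should be complete before the rings are joined.

Step 2
Reactants: 3 3,4,6-tribromo-2-nitrophenol
Product: 4 2-amino-3,4,6-tribromophenol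
Conditions: Fe powder (5 equiv), AcOH/EtOH (1:4), 70 °C
Reagents that add atoms: none
Why: Béchamp-type reduction, in which zerovalent iron in acetic acid transfers electrons to the nitro group only, the standard way to keep aryl C–Br bonds that catalytic hydrogenation would endanger.

Step 3
Reactants: 4 2-amino-3,4,6-tribromophenol
Product: 5 2,4,5-tribromo-6-diazocyclohexa-2,4-dien-1-one (the ortho-quinone diazide of ring A, also written as 3,4,6-tribromo-2-diazoniophenolate)
Conditions: t-BuONO (1.3 equiv), AcOH (cat.), MeCN, 0 °C, dark; taken up in 1,2-dichloroethane, dried, not concentrated to dryness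
Reagents that add atoms: tert-butyl nitrite, CC(C)(C)ON=O
Why: Diazotization of an ortho-aminophenol, in which nitrosation and dehydration give the arenediazonium ion, whose neighbouring hydroxyl (acidified by three bromines) loses its proton to leave the neutral, halogen-stabilised diazo oxide.

Step 4
Reactants: 5 2,4,5-tribromo-6-diazocyclohexa-2,4-dien-1-one; 6 2-bromophenol
Product: 8 3,4,6-tribromo-2-(2-bromophenoxy)phenol, via oxonium ylide (2-bromophenyl)(3,5,6-tribromo-2-oxidophenyl)oxonium 7 (not isolated)
Conditions: Rh2(OAc)4 (2 mol %), 6 (5 equiv), 4 Å molecular sieves, 1,2-dichloroethane, 60 °C, dark; 5 added by syringe pump over 4 h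
Reagents that add atoms: none
Why: Proposed new method: the dirhodium tetraacetate catalyst would bind the diazo carbon of 5 and expel N2 to give a catalyst-bound 2-oxocyclohexadienylidene, an electrophilic carbenoid that amounts to an aryl cation masked by its ortho-phenoxide; the hydroxyl oxygen of 6 would attack this planar carbon from above the ring in an early, outer-sphere step that the flanking C1 carbonyl and C3 bromine hinder little, rhodium would leave, and the already aromatic zwitterion 7 would collapse by proton transfer from the oxonium to the neighbouring phenoxide oxygen through a five-membered transition state. The closest known reaction types are the rhodium-catalysed O–H insertion of alpha-diazocarbonyl compounds into phenols, the same insertion of diazonaphthoquinones into alcohols, and the thermal decomposition of tetrahalogenated benzene diazo oxides in alcohols to 2-alkoxyphenols, but a monocyclic polybrominated diazo oxide with a phenol as O–H partner has not been shown. No ring is closed and no stereocentre is formed. The step needs O-attack over C-attack of the phenol (favoured by rhodium carboxylates and by the low ring nucleophilicity of 6), capture of the carbenoid over Wolff ring contraction (metal catalysis in the dark instead of photolysis, helped by the halogen substituents), and reaction with 6 over the more hindered product 8 (excess of 6 and slow addition of 5). Regiochemistry is fixed by the substrate, since the new C–O bond can form only at the carbon that carried nitrogen and the carbonyl oxygen becomes the free C1 hydroxyl.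

**Compound list**
1 | 3-bromo-2-nitrophenol | Oc1cccc(Br)c1[N+](=O)[O-] | starting material
2 | 3,4-dibromo-2-nitrophenol | Oc1ccc(Br)c(Br)c1[N+](=O)[O-] | intermediate
3 | 3,4,6-tribromo-2-nitrophenol | Oc1c(Br)cc(Br)c(Br)c1[N+](=O)[O-] | intermediate
4 | 2-amino-3,4,6-tribromophenol | Nc1c(O)c(Br)cc(Br)c1Br | intermediate
5 | 2,4,5-tribromo-6-diazocyclohexa-2,4-dien-1-one | O=C1C(Br)=CC(Br)=C(Br)C1=[N+]=[N-] | intermediate
6 | 2-bromophenol | Oc1ccccc1Br | starting material
7 | (2-bromophenyl)(3,5,6-tribromo-2-oxidophenyl)oxonium (oxonium ylide, zwitterion) | [O-]c1c(Br)cc(Br)c(Br)c1[OH+]c1ccccc1Br | intermediate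
8 | 3,4,6-tribromo-2-(2-bromophenoxy)phenol (achiral) | Oc1c(Br)cc(Br)c(Br)c1Oc1ccccc1Br | target

**Total step count:** 4. **Longest linear sequence:** 4 (1 → 3 → 4 → 5 → 8).

**Steps most likely to fail**

Step 4 (proposed new method). Several processes could divert it:
- ring contraction of the carbenoid to a cyclopentadienyl ketene that acylates the phenol;
- attack by a ring carbon of 6 or azo coupling at its para position;
- a second insertion into the product;
- slow loss of N2 at the catalyst, because the diazo carbon of a tribrominated diazo oxide is a weak donor.

The fallback uses known chemistry, sets out from amine 4 and returns at 8. Amine 4 would be diazotized with NaNO2 in aqueous H2SO4/AcOH and the diazonium ion consumed at once by KI (Sandmeyer-type iodination) to give 3,4,6-tribromo-2-iodophenol F1. Methylation (MeI, K2CO3, acetone) would give 3,4,6-tribromo-2-iodoanisole F2. Oxidation with mCPBA and TsOH·H2O in MeCN, followed by 1,3,5-trimethoxybenzene, would give (3,5,6-tribromo-2-methoxyphenyl)(2,4,6-trimethoxyphenyl)iodonium 4-methylbenzenesulfonate F3. Metal-free O-arylation of 2-bromophenol 6 with F3 (t-BuOK, THF, rt to 40 °C) should transfer the electron-poor, doubly ortho-substituted ring, leave every C–Br bond alone and give 1,2,5-tribromo-3-(2-bromophenoxy)-4-methoxybenzene F4. BBr3 in CH2Cl2 would then release 8.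

Step 3. The diazo oxide could lose N2 or undergo light-induced ring contraction during isolation, or the weakly basic amine could be diazotized incompletely. The fallback replaces the aromatic diazo oxide by an ordinary, storable diazo diketone and builds ring A as an arene afterwards; it sets out from 2-bromophenol 6 and returns at 8.
- Compound 6 would be joined to 2-diazocyclohexane-1,3-dione F5 (made from cyclohexane-1,3-dione by diazo transfer with 4-acetamidobenzenesulfonyl azide) by Rh2(OAc)4-catalysed O–H insertion, giving 2-(2-bromophenoxy)cyclohexane-1,3-dione F6 (present as its enol).
- Ph3P/Br2 with Et3N would turn one carbonyl into the vinyl bromide 3-bromo-2-(2-bromophenoxy)cyclohex-2-en-1-one F7, which places the C3 bromine without any aromatic regiochemistry.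
- Br2 (3 equiv) in AcOH with warming should brominate C6 and C4 through the enol and dienol and aromatise by loss of HBr to 8. This is a bromination–dehydrobromination of a cyclohexenone, a known way to bromophenols.

Step 2. Reduction of a ring that already carries three bromines could be accompanied by partial reductive loss of bromine, and the aminophenol could oxidise in air on isolation. The fallback reduces before brominating; it sets out from 1 and returns at 4. Fe/AcOH on 1 would give 2-amino-3-bromophenol F8, a known compound. F8 would be dibrominated as its anilinium salt (Br2, 2 equiv, conc. H2SO4 or HBr/AcOH), where the ammonium group (meta director) and the hydroxyl (ortho/para director) both point to C4 and C6. The resulting salt of 4 could be diazotized without liberating the free base.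

**Further compounds**
F1 | step 4 | 3,4,6-tribromo-2-iodophenol | Oc1c(Br)cc(Br)c(Br)c1I
F2 | step 4 | 3,4,6-tribromo-2-iodoanisole (1,2,5-tribromo-3-iodo-4-methoxybenzene) | COc1c(Br)cc(Br)c(Br)c1I
F3 | step 4 | (3,5,6-tribromo-2-methoxyphenyl)(2,4,6-trimethoxyphenyl)iodonium 4-methylbenzenesulfonate | COc1c(Br)cc(Br)c(Br)c1[I+]c1c(OC)cc(OC)cc1OC.Cc1ccc(cc1)S(=O)(=O)[O-]
F4 | step 4 | 1,2,5-tribromo-3-(2-bromophenoxy)-4-methoxybenzene | COc1c(Br)cc(Br)c(Br)c1Oc1ccccc1Br
F5 | step 3 | 2-diazocyclohexane-1,3-dione | O=C1CCCC(=O)C1=[N+]=[N-]
F6 | step 3 | 2-(2-bromophenoxy)cyclohexane-1,3-dione | O=C1CCCC(=O)C1Oc1ccccc1Br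
F7 | step 3 | 3-bromo-2-(2-bromophenoxy)cyclohex-2-en-1-one | O=C1CCCC(Br)=C1Oc1ccccc1Br
F8 | step 2 | 2-amino-3-bromophenol | Nc1c(O)cccc1Br
A1 | direct plan | 2-bromo-6-methoxyphenol | COc1cccc(Br)c1O
A2 | direct plan | 1-bromo-2-iodobenzene | Brc1ccccc1I
A3 | direct plan | 1-bromo-2-(2-bromophenoxy)-3-methoxybenzene | COc1cccc(Br)c1Oc1ccccc1Br
A4 | direct plan | 3-bromo-2-(2-bromophenoxy)phenol | Oc1cccc(Br)c1Oc1ccccc1Br
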